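**Assumptions (one line each)**
- The stereocentre is (R) (the danshensu-type lactate carbon), as derived from the SMILES.
- (R)-Danshensu, D-(+)-β-(3,4-dihydroxyphenyl)lactic acid, is commercially available. If it is not, D-DOPA with NaNO2/H2SO4 gives it with net retention.
- Every phenol and the carboxylic acid are masked as benzyl groups so that one hydrogenolysis at the end unmasks everything.
- Only substrates and products are numbered. Reagents are given by name and SMILES inside each step.

**Retrosynthesis**
1. Cut the ester to give the 4-aryl-6,7-dihydroxy-2-naphthoic acid and (R)-danshensu. The lactate stereocentre comes from the chiral pool and is never touched. All OH groups are carried as Bn ethers or a Bn ester for one final hydrogenolysis.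
2. Key step: form the new benzenoid ring by an aryne/2-pyrone [4+2] cycloaddition followed by loss of CO2. This combines 4,5-bis(benzyloxy)benzyne with methyl 3-bromocoumalate and places the CO2Me and Br meta to each other (naphthalene C2 and C4) in one operation.
3. Ring order: the pyrone ring is commercial. The aryne supplies the benzo ring with the 6,7-dioxygenation. The former pyrone carbons become the second ring of the naphthalene. The catechol aryl is then added at C4 by Suzuki coupling.

---

**Step 1**
Reactants: 1 (3,4-bis(benzyloxy)benzaldehyde)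
Product: 2 (3,4-bis(benzyloxy)phenol)
Conditions: mCPBA, CH2Cl2, 0 °C→rt; then K2CO3, MeOH, rt
Reagents that add atoms: mCPBA, OOC(=O)c1cccc(Cl)c1 (the O is inserted into the product)
Why: Baeyer–Villiger (Dakin-type) oxidation of an electron-rich aldehyde gives the aryl formate by aryl migration, and methanolysis frees the phenol.

**Step 2**
Reactants: 2
Product: 3 (2-bromo-4,5-bis(benzyloxy)phenol)
Conditions: NBS, CH2Cl2, –78→0 °C, dark
Reagents that add atoms: NBS, O=C1CCC(=O)N1Br (Br is retained)
Why: Electrophilic bromination goes ortho to OH and para to the 3-OBn, the less hindered activated position (as with 3,4-dimethoxyphenol).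

**Step 3**
Reactants: 3
Product: 4 ([2-bromo-4,5-bis(benzyloxy)phenoxy]trimethylsilane)
Conditions: HMDS, neat, 80 °C
Reagents that add atoms: HMDS, C[Si](C)(C)N[Si](C)(C)C (SiMe3 is retained)
Why: Silylation of the phenol sets up the O→C silyl transfer of the next step.

**Step 4**
Reactants: 4
Product: 5 (4,5-bis(benzyloxy)-2-(trimethylsilyl)phenyl triflate)
Conditions: n-BuLi, THF, –78→–40 °C; then Tf2O, –78 °C→rt
Reagents that add atoms: Tf2O, O=S(=O)(C(F)(F)F)OS(=O)(=O)C(F)(F)F (the Tf group is retained). n-BuLi leaves no atoms.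
Why: Br/Li exchange is followed by a retro-[1,4]-Brook O→C silyl migration to give the 2-silylphenoxide, which Tf2O traps (Kobayashi aryne precursor synthesis).

**Step 5**
Reactants: 6 (methyl coumalate, methyl 2-oxo-2H-pyran-5-carboxylate)
Product: 7 (methyl 3-bromo-2-oxo-2H-pyran-5-carboxylate)
Conditions: Br2, CH2Cl2, 0 °C→rt; then Et3N, 0 °C
Reagents that add atoms: Br2, BrBr (Br is retained)
Why: Proposed new method: Br2 should add across the less electron-rich C3=C4 bond of the pyrone, and E2 loss of HBr with Et3N then gives the 3-bromopyrone. The closest known reaction is the conversion of 2-pyrone to 3-bromo-2-pyrone with Br2 then Et3N; the 5-CO2Me substituent is the untested feature.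

**Step 6 (key step)**
Reactants: 7 and 5 (1.5 equiv)
Product: 8 (methyl 4-bromo-6,7-bis(benzyloxy)-2-naphthoate)
Conditions: CsF, MeCN, 50 °C
Reagents that add atoms: none (CsF only generates the aryne; CO2 and TMSF are lost)
Why: Fluoride unmasks 4,5-bis(benzyloxy)benzyne, which undergoes a [4+2] cycloaddition across C3/C6 of the pyrone, and the bridged lactone extrudes CO2 (retro-[4+2]) to aromatise irreversibly. The symmetric aryne removes any regiochemical issue, and the pyrone substitution pattern fixes Br and CO2Me meta to each other. There is no new stereocentre.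

**Step 7**
Reactants: 9 (4-bromo-1,2-bis(benzyloxy)benzene)
Product: 10 (2-[3,4-bis(benzyloxy)phenyl]-4,4,5,5-tetramethyl-1,3,2-dioxaborolane)
Conditions: B2pin2, PdCl2(dppf), KOAc, dioxane, 90 °C
Reagents that add atoms: B2pin2, CC1(C)OB(OC1(C)C)B2OC(C)(C)C(C)(C)O2 (the Bpin group is retained)
Why: Miyaura borylation gives the Suzuki partner under conditions that leave benzyl ethers intact.

**Step 8**
Reactants: 8 and 10
Product: 11 (methyl 4-[3,4-bis(benzyloxy)phenyl]-6,7-bis(benzyloxy)-2-naphthoate)
Conditions: Pd(PPh3)4 (5 mol %), K2CO3, dioxane/H2O 10:1, 90 °C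
Reagents that add atoms: none beyond the coupled aryl group delivered by 10 (a reactant)
Why: Suzuki–Miyaura coupling at the naphthyl C4 bromide installs the pendant catechol ring. The ester and benzyl ethers survive.

**Step 9**
Reactants: 11
Product: 12 (4-[3,4-bis(benzyloxy)phenyl]-6,7-bis(benzyloxy)-2-naphthoic acid)
Conditions: LiOH·H2O, THF/MeOH/H2O 3:1:1, 50 °C; then 1 M HCl
Reagents that add atoms: water, O (the carboxylate O comes from hydroxide/water)
Why: Saponification of the aryl methyl ester leaves the benzyl ethers untouched.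

**Step 10**
Reactants: 13 ((R)-danshensu, (R)-3-(3,4-dihydroxyphenyl)-2-hydroxypropanoic acid)
Product: 14 (benzyl (R)-3-[3,4-bis(benzyloxy)phenyl]-2-hydroxypropanoate)
Conditions: BnBr (3.2 equiv), K2CO3, DMF, rt
Reagents that add atoms: BnBr, BrCc1ccccc1 (three Bn groups are retained)
Why: Carboxylate and phenolate alkylation is faster than alkylation of the hindered secondary alcohol with mild K2CO3, so the OH stays free and the stereocentre is not touched.

**Step 11**
Reactants: 12 and 14
Product: 15 (the fully benzyl-protected eritrichin)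
Conditions: (COCl)2, cat. DMF, CH2Cl2, 0 °C, then concentrate; then 14, pyridine, cat. DMAP, CH2Cl2, 0 °C→rt
Reagents that add atoms: none (the Cl of the acid chloride is lost)
Why: Acylation of the secondary alcohol through the acid chloride with weak base at low temperature avoids epimerisation of the α-acyloxy ester, so the (R) centre is retained.

**Step 12**
Reactants: 15
Product: 16 (eritrichin)
Conditions: H2 (1 atm), 10% Pd/C, THF/MeOH 1:1, rt; purify by reverse-phase HPLC
Reagents that add atoms: none (only H is added)
Why: Hydrogenolysis removes all seven Bn groups (six aryl ethers and the benzyl ester) under neutral conditions. The aryl ester and the non-benzylic stereocentre are unaffected.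

---

**Checks performed**
- **Skeleton:** 16 is a 4-(3,4-dihydroxyphenyl)-6,7-dihydroxy-2-naphthoate ester of (R)-danshensu.
- **Atom bookkeeping:** Step 6 is C7H5BrO4 + C20H16O2 − CO2 = C26H21BrO4, which matches 8.
- **Stereochemistry:** The (R) centre is present only in 13, 14, 15 and 16, with the same neighbour order as the target SMILES. It is not exposed to strong base or acid at any point.

---

**Compound list**

| # | Name | SMILES | Role |
|---|---|---|---|
| 1 | 3,4-Bis(benzyloxy)benzaldehyde | O=Cc1ccc(OCc2ccccc2)c(OCc2ccccc2)c1 | starting material |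
| 2 | 3,4-Bis(benzyloxy)phenol | Oc1ccc(OCc2ccccc2)c(OCc2ccccc2)c1 | intermediate |
| 3 | 2-Bromo-4,5-bis(benzyloxy)phenol | Oc1cc(OCc2ccccc2)c(OCc2ccccc2)cc1Br | intermediate |
| 4 | [2-Bromo-4,5-bis(benzyloxy)phenoxy]trimethylsilane | C[Si](C)(C)Oc1cc(OCc2ccccc2)c(OCc2ccccc2)cc1Br | intermediate |
| 5 | 4,5-Bis(benzyloxy)-2-(trimethylsilyl)phenyl triflate | C[Si](C)(C)c1cc(OCc2ccccc2)c(OCc2ccccc2)cc1OS(=O)(=O)C(F)(F)F | intermediate (aryne precursor) |
| 6 | Methyl coumalate | COC(=O)C1=COC(=O)C=C1 | starting material |
| 7 | Methyl 3-bromo-2-oxo-2H-pyran-5-carboxylate | COC(=O)C1=COC(=O)C(Br)=C1 | intermediate |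
| 8 | Methyl 4-bromo-6,7-bis(benzyloxy)-2-naphthoate | COC(=O)c1cc(Br)c2cc(OCc3ccccc3)c(OCc3ccccc3)cc2c1 | intermediate |
| 9 | 4-Bromo-1,2-bis(benzyloxy)benzene | Brc1ccc(OCc2ccccc2)c(OCc2ccccc2)c1 | starting material |
| 10 | 3,4-Bis(benzyloxy)phenyl-Bpin | CC1(C)OB(OC1(C)C)c1ccc(OCc2ccccc2)c(OCc2ccccc2)c1 | intermediate |
| 11 | Methyl 4-[3,4-bis(benzyloxy)phenyl]-6,7-bis(benzyloxy)-2-naphthoate | COC(=O)c1cc(-c2ccc(OCc3ccccc3)c(OCc3ccccc3)c2)c2cc(OCc3ccccc3)c(OCc3ccccc3)cc2c1 | intermediate |
| 12 | 4-[3,4-Bis(benzyloxy)phenyl]-6,7-bis(benzyloxy)-2-naphthoic acid | OC(=O)c1cc(-c2ccc(OCc3ccccc3)c(OCc3ccccc3)c2)c2cc(OCc3ccccc3)c(OCc3ccccc3)cc2c1 | intermediate |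
| 13 | (R)-Danshensu | O[C@H](Cc1ccc(O)c(O)c1)C(=O)O | starting material |
| 14 | Benzyl (R)-3-[3,4-bis(benzyloxy)phenyl]-2-hydroxypropanoate | O[C@H](Cc1ccc(OCc2ccccc2)c(OCc2ccccc2)c1)C(=O)OCc1ccccc1 | intermediate |
| 15 | Per-benzylated eritrichin | O=C(O[C@H](Cc1ccc(OCc2ccccc2)c(OCc2ccccc2)c1)C(=O)OCc1ccccc1)c1cc(-c2ccc(OCc3ccccc3)c(OCc3ccccc3)c2)c2cc(OCc3ccccc3)c(OCc3ccccc3)cc2c1 | intermediate |
| 16 | Eritrichin | O=C(O[C@H](Cc1ccc(O)c(O)c1)C(=O)O)c1cc(-c2ccc(O)c(O)c2)c2cc(O)c(O)cc2c1 | target |

---

**Totals**
- Total steps: 12.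
- Longest linear sequence: 9 steps (1→2→3→4→5→8→11→12→15→16, i.e. Steps 1, 2, 3, 4, 6, 8, 9, 11, 12).

**Three steps most likely to fail**
1. **Step 5 (bromination of methyl coumalate).** The regiochemistry and the electron-poor ring are untested.
   - Fallback: drop the pyrone. Build methyl 4-bromo-6,7-bis(benzyloxy)-2-naphthoate (8) by a classical Friedel–Crafts route. Cyclise the 2-(3,4-bis(benzyloxy)benzyl)succinate half-ester to the 4-oxotetralin-2-carboxylate, then convert the ketone to the vinyl bromide or triflate and aromatise with DDQ.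
2. **Step 6 (aryne/pyrone cycloaromatisation).** The dialkoxyaryne is a sluggish, electron-rich dienophile, and the pyrone could be attacked by fluoride.
   - Fallback: use the same tetralone route, adding ArB(OH)2 by Suzuki coupling of the vinyl triflate, then DDQ, to reach 11 without any aryne.
3. **Step 12 (global hydrogenolysis of seven benzyl groups on an oxidation-prone polyphenol).** It may be incomplete, or the catechols may oxidise.
   - Fallback: switch the protecting-group strategy to a Lewis-acid debenzylation, BCl3·SMe2 with pentamethylbenzene as cation scavenger in CH2Cl2 at –78 °C, which avoids Pd and H2.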